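Ring F (O1''–C2''–C3''–C4''–C4a''–C8a'') carries the C3''-OH and C4''-OH cis to each other and anti to ring D on C2''. This is the pattern OsO4 leaves on a C3''=C4'' alkene, so that alkene is cut by ring-closing metathesis into the vinyl group on C2'' and the ortho-vinyl group of ring E.
The metathesis diene is an (S)-1-arylallyl aryl ether, made by iridium-catalysed branched etherification of a ring D cinnamyl carbonate with 5-(benzyloxy)-2-ethenylphenol. The carbonate comes from a ring D aryl triflate by Stille coupling.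
The C4–D2 bond is made before that by Friedel–Crafts reaction of 3,4,5-tris(benzyloxy)phenol with the upper flavan-3,4-diyl dipivalate, where the 3-pivalate participates and gives the 3,4-trans product.
The dipivalate is built by the same etherification, metathesis and dihydroxylation sequence. Rings therefore form in the order C (step 6), then F (step 15), followed by dihydroxylation, pivalate removal and hydrogenolysis of eight benzyl ethers.
Key step: step 15

Remarks before the steps
- Numbering: the upper flavan unit is unprimed (rings A and C, 2-aryl ring B). Ring D is the pyrogallol ring, with C2'' on D1, the upper C4 on D2 and oxygens on D3–D5. The lower unit is double-primed (benzo ring E, pyran ring F).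
- L is (Sa,Sc,Sc)-O,O'-(1,1'-binaphthyl-2,2'-diyl) N,N-bis(1-phenylethyl)phosphoramidite.
- Assumption: the sense of induction in steps 5 and 14 is taken from the behaviour of this catalyst class with cinnamyl carbonates and aryloxides, where the (Ra,Rc,Rc) ligand gives (R)-1-arylallyl aryl ethers. The (Sa,Sc,Sc) ligand is therefore specified, and the antipode would be used if the sense is the reverse.
- Aryloxide counter-ion: phenol 2 is used as its lithium salt 7 with the unhindered carbonate 6 (step 5) and as its more nucleophilic sodium salt 18 with the ortho-hindered carbonate 17 (step 14). Each salt is made in the flask of the step that uses it.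
- Descriptors: the ether carbon of dienes 8 and 19 and C2 of flavenes 9 and 20 is (S), because aryl outranks vinyl. The same spatial arrangement becomes (R) once C3 carries oxygen.
- Compounds 1 and 3 and the reagent (E)-3-(tributylstannyl)prop-2-en-1-ol are taken as catalogue compounds.

Step 1
Reactants: 1 4-(benzyloxy)-2-hydroxybenzaldehyde
Product: 2 5-(benzyloxy)-2-ethenylphenol
Conditions: Ph3PCH3Br (2.5 equiv), KOt-Bu (2.5 equiv), THF, 0 °C → rt
Reagents that add atoms: methyltriphenylphosphonium bromide, C[P+](c1ccccc1)(c1ccccc1)c1ccccc1.[Br-]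
Why: Wittig methylenation with excess ylide tolerates the phenoxide and converts the aldehyde into the styrene needed for both metatheses.

Step 2
Reactants: 3 3,4,5-tris(benzyloxy)benzaldehyde
Product: 4 ethyl (2E)-3-[3,4,5-tris(benzyloxy)phenyl]prop-2-enoate
Conditions: (EtO)2P(O)CH2CO2Et, NaH, THF, 0 °C → rt
Reagents that add atoms: triethyl phosphonoacetate, CCOC(=O)CP(=O)(OCC)OCC
Why: Horner–Wadsworth–Emmons olefination with a stabilised phosphonate anion should give the (E)-cinnamate.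

Step 3
Reactants: 4 ethyl (2E)-3-[3,4,5-tris(benzyloxy)phenyl]prop-2-enoate
Product: 5 (2E)-3-[3,4,5-tris(benzyloxy)phenyl]prop-2-en-1-ol
Conditions: i-Bu2AlH (2.5 equiv), CH2Cl2, −78 → 0 °C; aq. potassium sodium tartrate
Reagents that add atoms: none
Why: 1,2-Reduction of the unsaturated ester by the aluminium hydride gives the allylic alcohol and leaves the alkene geometry and the benzyl ethers intact.

Step 4
Reactants: 5 (2E)-3-[3,4,5-tris(benzyloxy)phenyl]prop-2-en-1-ol
Product: 6 methyl (2E)-3-[3,4,5-tris(benzyloxy)phenyl]prop-2-en-1-yl carbonate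
Conditions: ClCO2Me, pyridine, CH2Cl2, 0 °C
Reagents that add atoms: methyl chloroformate, COC(Cl)=O
Why: O-Acylation of the primary allylic alcohol with a chloroformate gives the linear allylic carbonate used as allyl electrophile.

Step 5
Reactants: 6 methyl (2E)-3-[3,4,5-tris(benzyloxy)phenyl]prop-2-en-1-yl carbonate; 2 5-(benzyloxy)-2-ethenylphenol
Product: 8 4-(benzyloxy)-1-ethenyl-2-({(1S)-1-[3,4,5-tris(benzyloxy)phenyl]prop-2-en-1-yl}oxy)benzene, via lithium aryloxide 7 (not isolated)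
Conditions: 2 (2 equiv), n-BuLi (2 equiv), THF, 0 °C; then 6, [Ir(cod)Cl]2 (2 mol %), L (4 mol %, catalyst preactivated with n-PrNH2), THF, 50 °C
Reagents that add atoms: none
Why: Iridium-catalysed asymmetric allylic etherification: the allyl iridium complex formed from the carbonate is attacked by the aryloxide at its aryl-bearing terminus to give the branched ether, and the (Sa,Sc,Sc) ligand sets the new (S) centre that becomes C2 of the upper unit.

Step 6
Reactants: 8 (S)-diene
Product: 9 (2S)-7-(benzyloxy)-2-[3,4,5-tris(benzyloxy)phenyl]-2H-chromene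
Conditions: second-generation Grubbs catalyst (H2IMes)(PCy3)Cl2Ru=CHPh (5 mol %), CH2Cl2 (0.01 M), 40 °C
Reagents that add atoms: none
Why: Ring-closing metathesis of an ortho-vinylaryl 1-arylallyl ether to a 2-aryl-2H-chromene closes ring C with loss of ethylene and leaves the C2 centre untouched.

Step 7
Reactants: 9 (2S)-7-(benzyloxy)-2-[3,4,5-tris(benzyloxy)phenyl]-2H-chromene
Product: 10 (2R,3S,4S)-7-(benzyloxy)-2-[3,4,5-tris(benzyloxy)phenyl]-3,4-dihydro-2H-chromene-3,4-diol (2,3-trans-3,4-cis)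
Conditions: OsO4 (2 mol %), NMO (1.5 equiv), acetone/H2O, rt
Reagents that add atoms: osmium tetroxide (catalytic oxygen carrier), O=[Os](=O)(=O)=O; N-methylmorpholine N-oxide, C[N+]1([O-])CCOCC1; water, O
Why: Catalytic OsO4/NMO syn-dihydroxylation of the flav-3-ene takes place on the face of C3=C4 opposite the C2 aryl group, which sets C3 (S) and C4 (S) as the 2,3-trans-3,4-cis diol.

Step 8
Reactants: 10 (2R,3S,4S)-diol
Product: 11 3,4-di-O-pivaloyl derivative of 10 (configuration unchanged; descriptors 2R,3R,4S)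
Conditions: PivCl, pyridine, DMAP, 50 °C
Reagents that add atoms: pivaloyl chloride, CC(C)(C)C(Cl)=O
Why: Double O-acylation gives a 4-pivalate that can ionise at the benzylic position and a 3-pivalate that can participate and later resists alkoxide.

Step 9
Reactants: 3 3,4,5-tris(benzyloxy)benzaldehyde
Product: 13 3,4,5-tris(benzyloxy)phenol, via aryl formate 12 (not isolated)
Conditions: mCPBA, CH2Cl2, 0 °C → rt; then K2CO3 (cat.), MeOH, rt
Reagents that add atoms: 3-chloroperbenzoic acid, OOC(=O)c1cccc(Cl)c1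
Why: Baeyer–Villiger (Dakin-type) oxidation of the electron-rich benzaldehyde proceeds by aryl migration to the aryl formate, which is methanolysed to the phenol.

Step 10
Reactants: 11 upper dipivalate; 13 3,4,5-tris(benzyloxy)phenol
Product: 14 (2R,3S,4S)-7-(benzyloxy)-4-[2,3,4-tris(benzyloxy)-6-hydroxyphenyl]-2-[3,4,5-tris(benzyloxy)phenyl]-3,4-dihydro-2H-chromen-3-yl pivalate (2,3-trans-3,4-trans)
Conditions: 13 (3 equiv), BF3·OEt2, CH2Cl2, −78 → −20 °C
Reagents that add atoms: none
Why: Friedel–Crafts alkylation: BF3 ionises the benzylic 4-pivalate (cation stabilised by O1 and the 7-benzyloxy group), the 3-pivalate closes on it to a cis-fused 1,3-dioxolan-2-ylium ion on the O3 face, and the phloroglucinol-type phenol, used in excess to prevent double alkylation, attacks C4 through its free position ortho to OH from the open face, which sets C4 (S) trans to O3.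

Step 11
Reactants: 14 ring D phenol
Product: 15 ring D aryl triflate (14 with OSO2CF3 on D1)
Conditions: Tf2O, pyridine, CH2Cl2, 0 °C
Reagents that add atoms: trifluoromethanesulfonic anhydride, O=S(=O)(OS(=O)(=O)C(F)(F)F)C(F)(F)F
Why: O-Sulfonylation of the only free hydroxyl converts the ring D phenol into an aryl triflate for cross-coupling.

Step 12
Reactants: 15 ring D aryl triflate
Product: 16 ring D (E)-allylic alcohol (15 with (1E)-3-hydroxyprop-1-en-1-yl on D1)
Conditions: (E)-Bu3SnCH=CHCH2OH, Pd(PPh3)4 (10 mol %), LiCl, CuCl, DMSO, 60 °C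
Reagents that add atoms: (E)-3-(tributylstannyl)prop-2-en-1-ol, CCCC[Sn](CCCC)(CCCC)/C=C/CO
Why: Stille cross-coupling (oxidative addition of zerovalent palladium into the aryl triflate, transmetalation of the vinylstannane assisted by CuCl and LiCl, reductive elimination) installs the (E)-hydroxypropenyl group with retention of alkene geometry under conditions suited to ortho-hindered partners.

Step 13
Reactants: 16 ring D (E)-allylic alcohol
Product: 17 ring D (E)-cinnamyl methyl carbonate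
Conditions: ClCO2Me, pyridine, CH2Cl2, 0 °C
Reagents that add atoms: methyl chloroformate, COC(Cl)=O
Why: Acylation of the sole free (primary allylic) hydroxyl with the chloroformate gives the linear allylic carbonate.

Step 14
Reactants: 17 ring D (E)-cinnamyl methyl carbonate; 2 5-(benzyloxy)-2-ethenylphenol
Product: 19 metathesis diene (17 in which D1 carries the (1S)-1-[5-(benzyloxy)-2-ethenylphenoxy]prop-2-en-1-yl group), via sodium aryloxide 18 (not isolated)
Conditions: 2 (2 equiv), NaH (2 equiv), THF, 0 °C → rt; then 17, [Ir(cod)Cl]2 (4 mol %), L (8 mol %, catalyst preactivated with n-PrNH2), THF, 50 °C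
Reagents that add atoms: none
Why: Iridium-catalysed asymmetric allylic etherification as in step 5, in which aryloxide attack at the benzylic allyl terminus gives the branched ether, the (Sa,Sc,Sc) ligand and not the remote upper-unit centres should set the (S) carbon that becomes C2'', the sodium aryloxide is taken because its higher nucleophilicity should help at an allyl terminus flanked by the ortho-substituted ring D, and the hindered pivalate should withstand the sparingly soluble sodium methoxide released.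

Step 15
Reactants: 19 metathesis diene
Product: 20 upper 3-O-pivaloyl 4-arylflavan joined through ring D to the lower (2S)-7-(benzyloxy)-2H-chromene (flav-3-ene)
Conditions: second-generation Grubbs catalyst (H2IMes)(PCy3)Cl2Ru=CHPh (10 mol %), 1,4-benzoquinone (20 mol %), CH2Cl2 (5 mM), 40 °C
Reagents that add atoms: none
Why: The ruthenium benzylidene exchanges with one of the two terminal alkenes of 19, and the new alkylidene undergoes intramolecular [2+2] cycloaddition with the other alkene followed by cycloreversion of the ruthenacyclobutane, which forms C3''=C4'' and releases ethylene. The closest known reaction is the ring-closing metathesis of ortho-vinylaryl allyl ethers to 2H-chromenes, 2-aryl cases included, and step 6 is the same reaction on the parent diene. Ring F closes as a six-membered ring by joining the two internal alkene carbons of a 1,7-diene, driven by loss of ethylene and by conjugation of the new cis alkene with ring E. No stereocentre is formed; C2'' from step 14 and C2, C3 and C4 of the upper unit are untouched, and C2'' later steers OsO4 to the opposite face. The step needs ring closure to win over intermolecular metathesis and over ruthenium hydride isomerisation of the allyl ether; the ortho placement of the two alkenes on the ether tether, high dilution and the benzoquinone additive secure this, and the pivalate and benzyl ethers are inert to the catalyst.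

Step 16
Reactants: 20 lower flav-3-ene
Product: 21 lower (2R,3S,4S)-3,4-diol with the upper 3-pivalate in place
Conditions: OsO4 (5 mol %), NMO (2 equiv), THF/acetone/H2O, rt
Reagents that add atoms: osmium tetroxide (catalytic oxygen carrier), O=[Os](=O)(=O)=O; N-methylmorpholine N-oxide, C[N+]1([O-])CCOCC1; water, O
Why: Catalytic OsO4/NMO syn-dihydroxylation of the ring F alkene from the face opposite ring D on C2'' sets C3'' (S) and C4'' (S) as the 2,3-trans-3,4-cis diol, the same facial preference as in step 7.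

Step 17
Reactants: 21 diol pivalate
Product: 22 octa-O-benzyl triol (upper 3-OH, lower 3'',4''-diol)
Conditions: i-Bu2AlH (6 equiv), CH2Cl2, −78 → 0 °C; aq. potassium sodium tartrate
Reagents that add atoms: none
Why: Reductive ester cleavage by the aluminium hydride removes the hindered 3-pivalate while the benzyl ethers and the diol (carried as aluminium alkoxides) are unaffected.

Step 18
Reactants: 22 octa-O-benzyl triol
Product: 23 CNP0205451.3
Conditions: H2 (1 atm), Pd(OH)2/C, THF/MeOH, rt, argon work-up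
Reagents that add atoms: none
Why: Catalytic hydrogenolysis removes the eight aryl benzyl ethers, which cleave faster under neutral conditions than the benzylic C–O bonds at C2, C2'' and C4'', and touches no stereocentre.

Compound list
1 | 4-(benzyloxy)-2-hydroxybenzaldehyde | O=Cc1ccc(OCc2ccccc2)cc1O | starting material
2 | 5-(benzyloxy)-2-ethenylphenol | C=Cc1ccc(OCc2ccccc2)cc1O | intermediate
3 | 3,4,5-tris(benzyloxy)benzaldehyde | O=Cc1cc(OCc2ccccc2)c(OCc2ccccc2)c(OCc2ccccc2)c1 | starting material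
4 | ethyl (2E)-3-[3,4,5-tris(benzyloxy)phenyl]prop-2-enoate | CCOC(=O)/C=C/c1cc(OCc2ccccc2)c(OCc2ccccc2)c(OCc2ccccc2)c1 | intermediate
5 | (2E)-3-[3,4,5-tris(benzyloxy)phenyl]prop-2-en-1-ol | OC/C=C/c1cc(OCc2ccccc2)c(OCc2ccccc2)c(OCc2ccccc2)c1 | intermediate
6 | methyl (2E)-3-[3,4,5-tris(benzyloxy)phenyl]prop-2-en-1-yl carbonate | COC(=O)OC/C=C/c1cc(OCc2ccccc2)c(OCc2ccccc2)c(OCc2ccccc2)c1 | intermediate
7 | lithium 5-(benzyloxy)-2-ethenylphenolate (not isolated) | [Li+].[O-]c1cc(OCc2ccccc2)ccc1C=C | intermediate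
8 | 4-(benzyloxy)-1-ethenyl-2-({(1S)-1-[3,4,5-tris(benzyloxy)phenyl]prop-2-en-1-yl}oxy)benzene | C=C[C@H](Oc1cc(OCc2ccccc2)ccc1C=C)c1cc(OCc2ccccc2)c(OCc2ccccc2)c(OCc2ccccc2)c1 | intermediate
9 | (2S)-7-(benzyloxy)-2-[3,4,5-tris(benzyloxy)phenyl]-2H-chromene | C1=C[C@@H](c2cc(OCc3ccccc3)c(OCc3ccccc3)c(OCc3ccccc3)c2)Oc2cc(OCc3ccccc3)ccc12 | intermediate
10 | (2R,3S,4S)-7-(benzyloxy)-2-[3,4,5-tris(benzyloxy)phenyl]-3,4-dihydro-2H-chromene-3,4-diol | O[C@@H]1[C@H](O)[C@@H](c2cc(OCc3ccccc3)c(OCc3ccccc3)c(OCc3ccccc3)c2)Oc2cc(OCc3ccccc3)ccc12 | intermediate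
11 | (2R,3R,4S)-7-(benzyloxy)-2-[3,4,5-tris(benzyloxy)phenyl]-3,4-dihydro-2H-chromene-3,4-diyl bis(2,2-dimethylpropanoate) (2,3-trans-3,4-cis) | CC(C)(C)C(=O)O[C@@H]1[C@H](OC(=O)C(C)(C)C)[C@@H](c2cc(OCc3ccccc3)c(OCc3ccccc3)c(OCc3ccccc3)c2)Oc2cc(OCc3ccccc3)ccc12 | intermediate
12 | 3,4,5-tris(benzyloxy)phenyl formate (not isolated) | O=COc1cc(OCc2ccccc2)c(OCc2ccccc2)c(OCc2ccccc2)c1 | intermediate
13 | 3,4,5-tris(benzyloxy)phenol | Oc1cc(OCc2ccccc2)c(OCc2ccccc2)c(OCc2ccccc2)c1 | intermediate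
14 | (2R,3S,4S)-7-(benzyloxy)-4-[2,3,4-tris(benzyloxy)-6-hydroxyphenyl]-2-[3,4,5-tris(benzyloxy)phenyl]-3,4-dihydro-2H-chromen-3-yl 2,2-dimethylpropanoate | c1ccccc1COc1ccc2c(c1)O[C@H](c1cc(OCc3ccccc3)c(OCc3ccccc3)c(OCc3ccccc3)c1)[C@@H](OC(=O)C(C)(C)C)[C@@H]2c1c(O)cc(OCc2ccccc2)c(OCc2ccccc2)c1OCc1ccccc1 | intermediate
15 | (2R,3S,4S)-7-(benzyloxy)-4-{2,3,4-tris(benzyloxy)-6-[(trifluoromethanesulfonyl)oxy]phenyl}-2-[3,4,5-tris(benzyloxy)phenyl]-3,4-dihydro-2H-chromen-3-yl 2,2-dimethylpropanoate | c1ccccc1COc1ccc2c(c1)O[C@H](c1cc(OCc3ccccc3)c(OCc3ccccc3)c(OCc3ccccc3)c1)[C@@H](OC(=O)C(C)(C)C)[C@@H]2c1c(OS(=O)(=O)C(F)(F)F)cc(OCc2ccccc2)c(OCc2ccccc2)c1OCc1ccccc1 | intermediate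
16 | (2R,3S,4S)-7-(benzyloxy)-4-{2,3,4-tris(benzyloxy)-6-[(1E)-3-hydroxyprop-1-en-1-yl]phenyl}-2-[3,4,5-tris(benzyloxy)phenyl]-3,4-dihydro-2H-chromen-3-yl 2,2-dimethylpropanoate | c1ccccc1COc1ccc2c(c1)O[C@H](c1cc(OCc3ccccc3)c(OCc3ccccc3)c(OCc3ccccc3)c1)[C@@H](OC(=O)C(C)(C)C)[C@@H]2c1c(/C=C/CO)cc(OCc2ccccc2)c(OCc2ccccc2)c1OCc1ccccc1 | intermediate
17 | (2R,3S,4S)-7-(benzyloxy)-4-{2,3,4-tris(benzyloxy)-6-[(1E)-3-[(methoxycarbonyl)oxy]prop-1-en-1-yl]phenyl}-2-[3,4,5-tris(benzyloxy)phenyl]-3,4-dihydro-2H-chromen-3-yl 2,2-dimethylpropanoate | c1ccccc1COc1ccc2c(c1)O[C@H](c1cc(OCc3ccccc3)c(OCc3ccccc3)c(OCc3ccccc3)c1)[C@@H](OC(=O)C(C)(C)C)[C@@H]2c1c(/C=C/COC(=O)OC)cc(OCc2ccccc2)c(OCc2ccccc2)c1OCc1ccccc1 | intermediate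
18 | sodium 5-(benzyloxy)-2-ethenylphenolate (not isolated) | [Na+].[O-]c1cc(OCc2ccccc2)ccc1C=C | intermediate
19 | (2R,3S,4S)-7-(benzyloxy)-4-{2,3,4-tris(benzyloxy)-6-[(1S)-1-[5-(benzyloxy)-2-ethenylphenoxy]prop-2-en-1-yl]phenyl}-2-[3,4,5-tris(benzyloxy)phenyl]-3,4-dihydro-2H-chromen-3-yl 2,2-dimethylpropanoate | c1ccccc1COc1ccc2c(c1)O[C@H](c1cc(OCc3ccccc3)c(OCc3ccccc3)c(OCc3ccccc3)c1)[C@@H](OC(=O)C(C)(C)C)[C@@H]2c1c([C@H](C=C)Oc2cc(OCc3ccccc3)ccc2C=C)cc(OCc2ccccc2)c(OCc2ccccc2)c1OCc1ccccc1 | intermediate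
20 | (2R,3S,4S)-7-(benzyloxy)-4-{2,3,4-tris(benzyloxy)-6-[(2S)-7-(benzyloxy)-2H-chromen-2-yl]phenyl}-2-[3,4,5-tris(benzyloxy)phenyl]-3,4-dihydro-2H-chromen-3-yl 2,2-dimethylpropanoate | c1ccccc1COc1ccc2c(c1)O[C@H](c1cc(OCc3ccccc3)c(OCc3ccccc3)c(OCc3ccccc3)c1)[C@@H](OC(=O)C(C)(C)C)[C@@H]2c1c([C@H]2Oc3cc(OCc4ccccc4)ccc3C=C2)cc(OCc2ccccc2)c(OCc2ccccc2)c1OCc1ccccc1 | intermediate
21 | (2R,3S,4S)-7-(benzyloxy)-4-{2,3,4-tris(benzyloxy)-6-[(2R,3S,4S)-7-(benzyloxy)-3,4-dihydroxy-3,4-dihydro-2H-chromen-2-yl]phenyl}-2-[3,4,5-tris(benzyloxy)phenyl]-3,4-dihydro-2H-chromen-3-yl 2,2-dimethylpropanoate | c1ccccc1COc1ccc2c(c1)O[C@H](c1cc(OCc3ccccc3)c(OCc3ccccc3)c(OCc3ccccc3)c1)[C@@H](OC(=O)C(C)(C)C)[C@@H]2c1c([C@H]2Oc3cc(OCc4ccccc4)ccc3[C@H](O)[C@@H]2O)cc(OCc2ccccc2)c(OCc2ccccc2)c1OCc1ccccc1 | intermediate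
22 | (2R,3S,4S)-7-(benzyloxy)-4-{2,3,4-tris(benzyloxy)-6-[(2R,3S,4S)-7-(benzyloxy)-3,4-dihydroxy-3,4-dihydro-2H-chromen-2-yl]phenyl}-2-[3,4,5-tris(benzyloxy)phenyl]-3,4-dihydro-2H-chromen-3-ol | c1ccccc1COc1ccc2c(c1)O[C@H](c1cc(OCc3ccccc3)c(OCc3ccccc3)c(OCc3ccccc3)c1)[C@@H](O)[C@@H]2c1c([C@H]2Oc3cc(OCc4ccccc4)ccc3[C@H](O)[C@@H]2O)cc(OCc2ccccc2)c(OCc2ccccc2)c1OCc1ccccc1 | intermediate
23 | CNP0205451.3, (2R,3S,4S)-2-{3,4,5-trihydroxy-2-[(2R,3S,4S)-3,7-dihydroxy-2-(3,4,5-trihydroxyphenyl)-3,4-dihydro-2H-chromen-4-yl]phenyl}-3,4-dihydro-2H-chromene-3,4,7-triol | Oc1ccc2c(c1)O[C@H](c1cc(O)c(O)c(O)c1)[C@@H](O)[C@@H]2c1c([C@H]2Oc3cc(O)ccc3[C@H](O)[C@@H]2O)cc(O)c(O)c1O | target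

Total step count: 18 steps.
Longest linear sequence: 16 steps (3 → 23 through steps 2–8 and 10–18).

Steps most likely to fail

1. Step 14. The allyl terminus sits next to the ortho-substituted ring D, so turnover may be slow and branched selectivity may erode, with attack drifting to the unhindered terminus. The fallback sets C2'' through an epoxide and sets out from allylic alcohol 16. Sharpless asymmetric epoxidation (Ti(Oi-Pr)4, L-(+)-diethyl tartrate, t-BuOOH, 4 Å sieves, CH2Cl2, −20 °C) should give the (2S,3S)-epoxy alcohol F1 under reagent control. Phenol 2 (Cs2CO3, DMF, 60 °C, or Ti(Oi-Pr)4 promotion) should open the benzylic epoxide carbon with inversion, as phenoxides do with 3-arylglycidols, to give the 3-aryloxy-1,2-diol F2. Corey–Winter olefination through the cyclic thiocarbonate F3 (1,1'-thiocarbonyldiimidazole, toluene, 80 °C; then P(OMe)3, 110 °C) removes the diol as the terminal alkene and rejoins the route at diene 19.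

2. Step 10. The flavan-4-yl cation may alkylate the phenol twice or attack ring A or ring B of a second molecule, or ionisation of the 4-pivalate by BF3 may not be clean. The fallback sets out from dipivalate 11. Exchange of the 4-pivalate for a thioether (PhCH2SH, BF3·OEt2, CH2Cl2, −78 °C, with 3-pivalate participation) should give the storable 3,4-trans 4-benzylsulfanyl flavan-3-yl pivalate F4. Thiophilic activation with AgBF4 in THF at 0 °C in the presence of phenol 13 then releases the same dioxolanylium ion slowly and without added Lewis acid, and the route is rejoined at 14.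

3. Step 18. The benzylic C4''–O bond of ring F may be hydrogenolysed in competition with debenzylation, and the free pyrogallol rings may oxidise during isolation. The fallback sets out from triol 22. Silylation of the three hydroxyls (t-BuMe2SiOTf, 2,6-lutidine, CH2Cl2, 0 °C → rt) should give the tris-silyl ether F5, whose benzylic C–O bond is shielded. Hydrogenolysis (H2, Pd(OH)2/C, EtOAc) then gives the octaphenol tris-silyl ether F6, and HF·pyridine in THF at 0 °C under argon removes the silyl groups to reach 23.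

Further compounds
F1 | step 14 | 16 in which D1 carries a (2S,3S)-3-(hydroxymethyl)oxiran-2-yl group | c1ccccc1COc1ccc2c(c1)O[C@H](c1cc(OCc3ccccc3)c(OCc3ccccc3)c(OCc3ccccc3)c1)[C@@H](OC(=O)C(C)(C)C)[C@@H]2c1c([C@@H]3O[C@H]3CO)cc(OCc2ccccc2)c(OCc2ccccc2)c1OCc1ccccc1
F2 | step 14 | 16 in which D1 carries a (1R,2S)-1-[5-(benzyloxy)-2-ethenylphenoxy]-2,3-dihydroxypropyl group | c1ccccc1COc1ccc2c(c1)O[C@H](c1cc(OCc3ccccc3)c(OCc3ccccc3)c(OCc3ccccc3)c1)[C@@H](OC(=O)C(C)(C)C)[C@@H]2c1c([C@@H](Oc2cc(OCc3ccccc3)ccc2C=C)[C@@H](O)CO)cc(OCc2ccccc2)c(OCc2ccccc2)c1OCc1ccccc1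
F3 | step 14 | cyclic thiocarbonate (1,3-dioxolane-2-thione) of diol F2 | c1ccccc1COc1ccc2c(c1)O[C@H](c1cc(OCc3ccccc3)c(OCc3ccccc3)c(OCc3ccccc3)c1)[C@@H](OC(=O)C(C)(C)C)[C@@H]2c1c([C@@H](Oc2cc(OCc3ccccc3)ccc2C=C)[C@@H]2COC(=S)O2)cc(OCc2ccccc2)c(OCc2ccccc2)c1OCc1ccccc1
F4 | step 10 | (2R,3R,4R)-4-(benzylsulfanyl)-7-(benzyloxy)-2-[3,4,5-tris(benzyloxy)phenyl]-3,4-dihydro-2H-chromen-3-yl 2,2-dimethylpropanoate (2,3-trans-3,4-trans) | c1ccccc1CS[C@H]1[C@H](OC(=O)C(C)(C)C)[C@@H](c2cc(OCc3ccccc3)c(OCc3ccccc3)c(OCc3ccccc3)c2)Oc2cc(OCc3ccccc3)ccc12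
F5 | step 18 | 3,3'',4''-tris-O-(tert-butyldimethylsilyl) derivative of 22 | c1ccccc1COc1ccc2c(c1)O[C@H](c1cc(OCc3ccccc3)c(OCc3ccccc3)c(OCc3ccccc3)c1)[C@@H](O[Si](C)(C)C(C)(C)C)[C@@H]2c1c([C@H]2Oc3cc(OCc4ccccc4)ccc3[C@H](O[Si](C)(C)C(C)(C)C)[C@@H]2O[Si](C)(C)C(C)(C)C)cc(OCc2ccccc2)c(OCc2ccccc2)c1OCc1ccccc1
F6 | step 18 | 3,3'',4''-tris-O-(tert-butyldimethylsilyl) derivative of 23 | Oc1ccc2c(c1)O[C@H](c1cc(O)c(O)c(O)c1)[C@@H](O[Si](C)(C)C(C)(C)C)[C@@H]2c1c([C@H]2Oc3cc(O)ccc3[C@H](O[Si](C)(C)C(C)(C)C)[C@@H]2O[Si](C)(C)C(C)(C)C)cc(O)c(O)c1O
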